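Locants: the flavanone half is C2–C8a (rings A and C) and carries catechol ring B' (C1'–C6'). The luteolin half is C2''–C8a'' (rings A'' and C'') and carries catechol ring B''' (C1'''–C6''').
Enabling feature: ring A'' (C4a'', C5'', C6'', C7'', C8'', C8a'') is a 1,3,5-trioxygenated benzene. Its C8'' sits between the oxygen-bearing C7'' and C8a'' and holds C2' of ring B'. An aryl ynol ether supplies C8''–C7'' with aryl and oxygen already in place, and a 3-alkoxycyclobutenone supplies C8a'', C4a'', C5'' and C6''. The tetra-ortho-substituted C2'–C8'' bond therefore begins as an unhindered aryl–alkyne bond and is never made between two arenes.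
Cuts, in retrosynthetic order: eight O–benzyl bonds; O1–C2 and C2–C3 of ring C (oxa-Michael, Knoevenagel); C4a''–C4'', C4''–C3'' and O1''–C2'' of ring C'' (carbonylative annulation); C8''–C8a'' and C6''–C7'' of ring A'' (benzannulation, with C4a''–C8a'' re-closed); C2'–C(sp) (Sonogashira).
Forward order: ring B' is bought, ring A'' is grown on its alkyne, ring C'' is annulated together with ring B''', and ring C is closed last onto the bought ring A.
Stereochemistry: C2 (S) is the only defined stereocentre. It is set by a cinchona-thiourea-catalysed oxa-Michael closure of an alkylidene β-ketoester, and everything after it is acidic or neutral, so retro-Michael scrambling is avoided.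

Key step: step 8

Assumption: the target structure defines only C2. The hindered C2'–C8'' axis forms without control in step 8, is carried as a mixture of atropisomers, and is left open in every SMILES below.
Assumption: the thiourea pseudoenantiomer (quinidine- or quinine-derived) that gives 2S is fixed in a model cyclisation, and the route is written for it.
Abbreviations: Bn = benzyl; TBS = tert-butyldimethylsilyl; TIPS = triisopropylsilyl; Ar1 = 2,3-bis(benzyloxy)-6-(TBSO-methyl)phenyl (ring B'); Fl = 5,7-bis(benzyloxy)-2-[3,4-bis(benzyloxy)phenyl]-4-oxo-4H-chromen-8-yl.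

Step 1
Reactants: 1 2-bromo-3-hydroxy-4-methoxybenzaldehyde
Product: 2 2-bromo-3,4-dihydroxybenzaldehyde
Conditions: BBr3 (2.5 equiv), CH2Cl2, −78 °C to rt; H2O
Reagents that add atoms: none
Why: Lewis-acid aryl methyl ether cleavage, in which boron binds the ether oxygen and bromide removes the methyl group by SN2 attack, is tolerated by aryl bromides and benzaldehydes at low temperature.

Step 2
Reactants: 2 2-bromo-3,4-dihydroxybenzaldehyde
Product: 3 3,4-bis(benzyloxy)-2-bromobenzaldehyde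
Conditions: BnBr (2.3 equiv), K2CO3, DMF, 60 °C
Reagents that add atoms: benzyl bromide, BrCc1ccccc1
Why: Williamson etherification of both phenoxides installs the hydrogenolysable group that protects every phenol of the route.

Step 3
Reactants: 3 3,4-bis(benzyloxy)-2-bromobenzaldehyde; 4 ethynyltrimethylsilane
Product: 5 3,4-bis(benzyloxy)-2-[(trimethylsilyl)ethynyl]benzaldehyde
Conditions: PdCl2(PPh3)2 (5 mol %), CuI (10 mol %), Et3N, DMF, 80 °C, sealed tube
Reagents that add atoms: none
Why: Sonogashira coupling is run at the aldehyde stage because the ortho formyl group speeds oxidative addition of zerovalent palladium into the flanked C–Br bond, and the slim alkyne creates the future C2'–C8'' bond without steric penalty.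

Step 4
Reactants: 5 3,4-bis(benzyloxy)-2-[(trimethylsilyl)ethynyl]benzaldehyde
Product: 7 [3,4-bis(benzyloxy)-2-ethynylphenyl]methanol, via silylalkynyl benzyl alcohol 6 (not isolated)
Conditions: NaBH4, MeOH/THF, 0 °C; then K2CO3 (0.2 equiv), rt
Reagents that add atoms: none
Why: Borohydride reduction of the aldehyde is followed in the same methanolic flask by carbonate-catalysed protiodesilylation of the alkyne, and at room temperature a 2-ethynylbenzyl alcohol does not cyclise.

Step 5
Reactants: 7 [3,4-bis(benzyloxy)-2-ethynylphenyl]methanol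
Product: 8 tert-butyl{[3,4-bis(benzyloxy)-2-ethynylbenzyl]oxy}dimethylsilane
Conditions: TBSCl, imidazole, CH2Cl2, rt
Reagents that add atoms: tert-butyldimethylsilyl chloride, CC(C)(C)[Si](C)(C)Cl
Why: Imidazole-promoted silylation masks C1' as an inert silyloxymethyl group that withstands organolithium, peroxide, heat and palladium catalysis.

Step 6
Reactants: 8 tert-butyl{[3,4-bis(benzyloxy)-2-ethynylbenzyl]oxy}dimethylsilane
Product: 11 tert-butyl{[3,4-bis(benzyloxy)-2-({[tri(propan-2-yl)silyl]oxy}ethynyl)benzyl]oxy}dimethylsilane, via lithium acetylide 9 (not isolated), via lithium ynolate 10 (not isolated)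
Conditions: n-BuLi, THF, −78 °C; t-BuOOLi (from t-BuOOH and LiN(SiMe3)2, THF, −78 °C), −78 to 0 °C; TIPSOTf, −78 to 0 °C
Reagents that add atoms: tert-butyl hydroperoxide (as its lithium salt), CC(C)(C)OO; triisopropylsilyl trifluoromethanesulfonate, CC(C)[Si](OS(=O)(=O)C(F)(F)F)(C(C)C)C(C)C
Why: Electrophilic oxygenation of a lithium acetylide by lithium tert-butyl peroxide (attack at the peroxide oxygen, loss of tert-butoxide) gives the ynolate, the hard silyl triflate traps it on oxygen, and the bulky silyl group makes the ynol ether stable to isolation.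

Step 7
Reactants: 12 3-ethoxycyclobut-2-en-1-one
Product: 13 3-(benzyloxy)cyclobut-2-en-1-one
Conditions: BnOH (3 equiv), camphorsulfonic acid (5 mol %), toluene, 35 °C, reduced pressure (removal of EtOH)
Reagents that add atoms: benzyl alcohol, OCc1ccccc1
Why: Acid-catalysed transetherification of a vinylogous ester proceeds by protonation on the carbonyl oxygen, addition of benzyl alcohol at C3 and loss of ethanol, and stripping the volatile ethanol well below the ring-opening temperature drives the exchange.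

Step 8
Reactants: 11 tert-butyl{[3,4-bis(benzyloxy)-2-({[tri(propan-2-yl)silyl]oxy}ethynyl)benzyl]oxy}dimethylsilane; 13 3-(benzyloxy)cyclobut-2-en-1-one
Product: 18 2-Ar1-5-(benzyloxy)-3-(TIPSO)phenol, via vinylketene 14 (not isolated), via vinylcyclobutenone 15 (not isolated), via dienylketene 16 (not isolated), via cyclohexadienone 17 (not isolated)
Conditions: toluene, 80 °C then 110 °C, argon; 13 (2 equiv) added over several hours
Reagents that add atoms: none
Why: Heat opens 13 by 4π electrocyclic cleavage of its C1–C4 bond to the 3-benzyloxy vinylketene 14, whose ketene carbon is attacked by the nucleophilic, aryl-bearing alkyne carbon of 11 in a [2+2] cycloaddition that gives 15 and makes C8''–C8a'' and C6''–C7''. A second 4π opening turns 15 into dienylketene 16, ring A'' closes by 6π electrocyclisation between the methylene terminus (C4a'') and the ketene carbon (C8a''), and dienone 17 tautomerises irreversibly to phenol 18. This is the Danheiser benzannulation in its siloxyalkyne variant, the established entry to monosilylated resorcinols. No stereocentre survives, since the sp3 carbon of 15 is lost on ring opening and the new C2'–C8'' axis forms without control. The only selectivity needed is the orientation of the [2+2] step, and it follows from the ynol ether polarisation (oxygen pushes electron density onto the carbon bearing ring B'), so the aryl group must end between the silyloxy carbon and the single free hydroxyl, the future O1''. The linear alkyne holds both ortho substituents of ring B' away from the reacting carbons, and slow addition of 13 keeps 14 dilute so that ketene dimerisation and O-acylation of 18 stay minor.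

Step 9
Reactants: 18 2-Ar1-5-(benzyloxy)-3-(TIPSO)phenol
Product: 19 2-Ar1-5-(benzyloxy)-6-iodo-3-(TIPSO)phenol
Conditions: NIS (1.0 equiv), CH2Cl2, −40 to 0 °C, dark
Reagents that add atoms: N-iodosuccinimide, O=C1CCC(=O)N1I
Why: In this electrophilic aromatic iodination both open positions are activated by three oxygens, but C6'' is walled in by the triisopropylsilyloxy group (pushed toward it by ring B') and the benzyloxy group, whereas C4a'' lies next to the small hydrogen-bond-donating hydroxyl, so one equivalent of reagent in a non-polar solvent should iodinate ortho to the phenol.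

Step 10
Reactants: 20 3,4-bis(benzyloxy)benzaldehyde
Product: 21 1,2-bis(benzyloxy)-4-ethynylbenzene
Conditions: dimethyl (1-diazo-2-oxopropyl)phosphonate, K2CO3 (2 equiv), MeOH/THF, rt
Reagents that add atoms: dimethyl (1-diazo-2-oxopropyl)phosphonate, COP(=O)(OC)C(=[N+]=[N-])C(C)=O
Why: Ohira–Bestmann homologation (methanolysis to the diazomethylphosphonate anion, olefination, loss of N2 and 1,2-shift of the alkylidene carbene) converts non-enolisable aryl aldehydes into terminal alkynes under mild base.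

Step 11
Reactants: 19 2-Ar1-5-(benzyloxy)-6-iodo-3-(TIPSO)phenol; 21 1,2-bis(benzyloxy)-4-ethynylbenzene
Product: 24 8-Ar1-5-(benzyloxy)-2-[3,4-bis(benzyloxy)phenyl]-7-(TIPSO)-4H-chromen-4-one, via hydroxyaryl ynone 22 (not isolated), via enaminone 23 (not isolated)
Conditions: PdCl2(dppf) (5 mol %), CO (10 bar), Et2NH, 100 °C
Reagents that add atoms: carbon monoxide, [C-]#[O+]
Why: In this palladium-catalysed carbonylative annulation of an o-iodophenol with a terminal alkyne, oxidative addition of zerovalent palladium, CO insertion and acyl–alkynyl coupling give 22, diethylamine adds to give 23, and addition–elimination by the phenol oxygen closes ring C'' in the six-membered flavone sense instead of the five-membered aurone sense.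

Step 12
Reactants: 24 8-Ar1-5-(benzyloxy)-2-[3,4-bis(benzyloxy)phenyl]-7-(TIPSO)-4H-chromen-4-one
Product: 25 5-(benzyloxy)-2-[3,4-bis(benzyloxy)phenyl]-8-[2,3-bis(benzyloxy)-6-(hydroxymethyl)phenyl]-7-hydroxy-4H-chromen-4-one
Conditions: TBAF (3 equiv), THF, 0 °C to rt
Reagents that add atoms: none
Why: Fluoride-driven desilylation removes the aryl and the primary alkyl silyl ether together, so any partial loss of the phenolic silyl group in step 11 does not matter.

Step 13
Reactants: 25 5-(benzyloxy)-2-[3,4-bis(benzyloxy)phenyl]-8-[2,3-bis(benzyloxy)-6-(hydroxymethyl)phenyl]-7-hydroxy-4H-chromen-4-one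
Product: 26 5,7-bis(benzyloxy)-2-[3,4-bis(benzyloxy)phenyl]-8-[2,3-bis(benzyloxy)-6-(hydroxymethyl)phenyl]-4H-chromen-4-one
Conditions: BnBr (1.2 equiv), K2CO3, DMF, 40 °C
Reagents that add atoms: benzyl bromide, BrCc1ccccc1
Why: Carbonate deprotonates only the acidic 7''-phenol, so the Williamson benzylation spares the alcohol, and capping this oxygen prevents six-membered lactol formation with the coming aldehyde and protonation of the basic catalyst in step 18.

Step 14
Reactants: 26 5,7-bis(benzyloxy)-2-[3,4-bis(benzyloxy)phenyl]-8-[2,3-bis(benzyloxy)-6-(hydroxymethyl)phenyl]-4H-chromen-4-one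
Product: 27 3,4-bis(benzyloxy)-2-Fl-benzaldehyde
Conditions: Dess–Martin periodinane, CH2Cl2, rt
Reagents that add atoms: none
Why: Dess–Martin oxidation takes hindered benzylic alcohols to aldehydes under mild conditions that leave benzyl ethers and the pyrone untouched.

Step 15
Reactants: 28 2,4,6-trihydroxyacetophenone
Product: 29 1-[2,4-bis(benzyloxy)-6-hydroxyphenyl]ethan-1-one
Conditions: BnBr (2.05 equiv), K2CO3, acetone, reflux
Reagents that add atoms: benzyl bromide, BrCc1ccccc1
Why: In this Williamson etherification one ortho hydroxyl stays locked in a hydrogen bond to the ketone and is much less nucleophilic, so two equivalents of halide stop at the dibenzyl ether.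

Step 16
Reactants: 29 1-[2,4-bis(benzyloxy)-6-hydroxyphenyl]ethan-1-one
Product: 30 tert-butyl 3-[2,4-bis(benzyloxy)-6-hydroxyphenyl]-3-oxopropanoate
Conditions: LiN(SiMe3)2 (3.3 equiv), THF, −78 °C; Boc2O (1.1 equiv), −78 to 0 °C
Reagents that add atoms: di-tert-butyl dicarbonate, CC(C)(C)OC(=O)OC(=O)OC(C)(C)C
Why: Claisen-type C-acylation of the lithium enolate gives the β-ketoester, any carbonate formed on the phenoxide is carried to the same product by Baker–Venkataraman-type O-to-C transfer under the excess base, and the tert-butyl ester resists lactonisation to a 4-hydroxycoumarin.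

Step 17
Reactants: 27 3,4-bis(benzyloxy)-2-Fl-benzaldehyde; 30 tert-butyl 3-[2,4-bis(benzyloxy)-6-hydroxyphenyl]-3-oxopropanoate
Product: 31 tert-butyl 2-[2,4-bis(benzyloxy)-6-hydroxybenzoyl]-3-[3,4-bis(benzyloxy)-2-Fl-phenyl]prop-2-enoate (alkene geometry unassigned)
Conditions: piperidine (20 mol %), AcOH (20 mol %), 4 Å MS, toluene, rt
Reagents that add atoms: none
Why: Knoevenagel condensation of the doubly activated methylene forms C2=C3 under nearly neutral amine/acid catalysis, which spares the base-sensitive pyrone the hydroxide of a Claisen–Schmidt reaction and delivers a stronger Michael acceptor.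

Step 18
Reactants: 31 tert-butyl 2-[2,4-bis(benzyloxy)-6-hydroxybenzoyl]-3-[3,4-bis(benzyloxy)-2-Fl-phenyl]prop-2-enoate
Product: 33 (2S)-5,7-bis(benzyloxy)-2-[3,4-bis(benzyloxy)-2-Fl-phenyl]-2,3-dihydro-4H-chromen-4-one, via flavanone tert-butyl ester 32 (not isolated)
Conditions: N-[3,5-bis(trifluoromethyl)phenyl]thiourea of 9-amino-9-deoxy-epi-quinidine or 9-amino-9-deoxy-epi-quinine (10 mol %, pseudoenantiomer giving (2S)-33), toluene, −25 °C; then TsOH·H2O, 80 °C
Reagents that add atoms: none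
Why: In this bifunctional-thiourea-catalysed intramolecular oxa-Michael addition (6-endo-trig) the thiourea binds the β-ketoester carbonyls while the quinuclidine deprotonates the phenol, so O1 reaches one face of C2 and sets 2S under catalyst control, after which acid cleaves the tert-butyl ester and the β-keto acid loses CO2 without touching C2.

Step 19
Reactants: 33 (2S)-5,7-bis(benzyloxy)-2-[3,4-bis(benzyloxy)-2-Fl-phenyl]-2,3-dihydro-4H-chromen-4-one
Product: 34 (2S)-2-{2-[2-(3,4-dihydroxyphenyl)-5,7-dihydroxy-4-oxo-4H-chromen-8-yl]-3,4-dihydroxyphenyl}-5,7-dihydroxy-2,3-dihydro-4H-chromen-4-one (CNP0265600.1)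
Conditions: H2 (1 atm), Pd/C (10 wt %), THF/MeOH, rt
Reagents that add atoms: none
Why: Catalytic hydrogenolysis removes all eight benzyl ethers in a neutral medium in which the flavone double bond and the flavanone ketone are normally retained and C2 cannot epimerise by base-induced ring opening.

Compound list
1 | 2-bromo-3-hydroxy-4-methoxybenzaldehyde | COc1ccc(C=O)c(Br)c1O | starting material
2 | 2-bromo-3,4-dihydroxybenzaldehyde | O=Cc1ccc(O)c(O)c1Br | intermediate
3 | 3,4-bis(benzyloxy)-2-bromobenzaldehyde | O=Cc1ccc(OCc2ccccc2)c(OCc2ccccc2)c1Br | intermediate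
4 | ethynyltrimethylsilane | C#C[Si](C)(C)C | starting material
5 | 3,4-bis(benzyloxy)-2-[(trimethylsilyl)ethynyl]benzaldehyde | O=Cc1ccc(OCc2ccccc2)c(OCc2ccccc2)c1C#C[Si](C)(C)C | intermediate
6 | {3,4-bis(benzyloxy)-2-[(trimethylsilyl)ethynyl]phenyl}methanol | OCc1ccc(OCc2ccccc2)c(OCc2ccccc2)c1C#C[Si](C)(C)C | intermediate
7 | [3,4-bis(benzyloxy)-2-ethynylphenyl]methanol | OCc1ccc(OCc2ccccc2)c(OCc2ccccc2)c1C#C | intermediate
8 | tert-butyl{[3,4-bis(benzyloxy)-2-ethynylbenzyl]oxy}dimethylsilane | C#Cc1c(CO[Si](C)(C)C(C)(C)C)ccc(OCc2ccccc2)c1OCc1ccccc1 | intermediate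
9 | lithium acetylide of 8 | [Li+].[C-]#Cc1c(CO[Si](C)(C)C(C)(C)C)ccc(OCc2ccccc2)c1OCc1ccccc1 | intermediate
10 | lithium 2-Ar1-ethynolate | [Li+].[O-]C#Cc1c(CO[Si](C)(C)C(C)(C)C)ccc(OCc2ccccc2)c1OCc1ccccc1 | intermediate
11 | tert-butyl{[3,4-bis(benzyloxy)-2-({[tri(propan-2-yl)silyl]oxy}ethynyl)benzyl]oxy}dimethylsilane (aryl siloxyalkyne) | CC(C)[Si](OC#Cc1c(CO[Si](C)(C)C(C)(C)C)ccc(OCc2ccccc2)c1OCc1ccccc1)(C(C)C)C(C)C | intermediate
12 | 3-ethoxycyclobut-2-en-1-one | CCOC1=CC(=O)C1 | starting material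
13 | 3-(benzyloxy)cyclobut-2-en-1-one | O=C1C=C(OCc2ccccc2)C1 | intermediate
14 | 3-(benzyloxy)buta-1,3-dien-1-one (vinylketene) | C=C(OCc1ccccc1)C=C=O | intermediate
15 | 2-Ar1-4-[1-(benzyloxy)ethenyl]-3-(TIPSO)cyclobut-2-en-1-one (racemic at C4) | O=C1C(c2c(CO[Si](C)(C)C(C)(C)C)ccc(OCc3ccccc3)c2OCc2ccccc2)=C(O[Si](C(C)C)(C(C)C)C(C)C)C1C(=C)OCc1ccccc1 | intermediate
16 | 2-Ar1-5-(benzyloxy)-3-(TIPSO)hexa-1,3,5-trien-1-one, ketene and vinyl termini cis on the central double bond | O=C=C(c1c(CO[Si](C)(C)C(C)(C)C)ccc(OCc2ccccc2)c1OCc1ccccc1)/C(O[Si](C(C)C)(C(C)C)C(C)C)=C\C(=C)OCc1ccccc1 | intermediate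
17 | 2-Ar1-5-(benzyloxy)-3-(TIPSO)cyclohexa-2,4-dien-1-one | O=C1CC(OCc2ccccc2)=CC(O[Si](C(C)C)(C(C)C)C(C)C)=C1c1c(CO[Si](C)(C)C(C)(C)C)ccc(OCc2ccccc2)c1OCc1ccccc1 | intermediate
18 | 2-Ar1-5-(benzyloxy)-3-(TIPSO)phenol | Oc1cc(OCc2ccccc2)cc(O[Si](C(C)C)(C(C)C)C(C)C)c1-c1c(CO[Si](C)(C)C(C)(C)C)ccc(OCc2ccccc2)c1OCc1ccccc1 | intermediate
19 | 2-Ar1-5-(benzyloxy)-6-iodo-3-(TIPSO)phenol | Oc1c(I)c(OCc2ccccc2)cc(O[Si](C(C)C)(C(C)C)C(C)C)c1-c1c(CO[Si](C)(C)C(C)(C)C)ccc(OCc2ccccc2)c1OCc1ccccc1 | intermediate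
20 | 3,4-bis(benzyloxy)benzaldehyde | O=Cc1ccc(OCc2ccccc2)c(OCc2ccccc2)c1 | starting material
21 | 1,2-bis(benzyloxy)-4-ethynylbenzene | C#Cc1ccc(OCc2ccccc2)c(OCc2ccccc2)c1 | intermediate
22 | 1-[3-Ar1-6-(benzyloxy)-2-hydroxy-4-(TIPSO)phenyl]-3-[3,4-bis(benzyloxy)phenyl]prop-2-yn-1-one | O=C(C#Cc1ccc(OCc2ccccc2)c(OCc2ccccc2)c1)c1c(OCc2ccccc2)cc(O[Si](C(C)C)(C(C)C)C(C)C)c(-c2c(CO[Si](C)(C)C(C)(C)C)ccc(OCc3ccccc3)c2OCc2ccccc2)c1O | intermediate
23 | 1-[3-Ar1-6-(benzyloxy)-2-hydroxy-4-(TIPSO)phenyl]-3-[3,4-bis(benzyloxy)phenyl]-3-(diethylamino)prop-2-en-1-one (alkene geometry unassigned) | CCN(CC)C(=CC(=O)c1c(OCc2ccccc2)cc(O[Si](C(C)C)(C(C)C)C(C)C)c(-c2c(CO[Si](C)(C)C(C)(C)C)ccc(OCc3ccccc3)c2OCc2ccccc2)c1O)c1ccc(OCc2ccccc2)c(OCc2ccccc2)c1 | intermediate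
24 | 8-Ar1-5-(benzyloxy)-2-[3,4-bis(benzyloxy)phenyl]-7-(TIPSO)-4H-chromen-4-one | O=c1cc(-c2ccc(OCc3ccccc3)c(OCc3ccccc3)c2)oc2c(-c3c(CO[Si](C)(C)C(C)(C)C)ccc(OCc4ccccc4)c3OCc3ccccc3)c(O[Si](C(C)C)(C(C)C)C(C)C)cc(OCc3ccccc3)c12 | intermediate
25 | 5-(benzyloxy)-2-[3,4-bis(benzyloxy)phenyl]-8-[2,3-bis(benzyloxy)-6-(hydroxymethyl)phenyl]-7-hydroxy-4H-chromen-4-one | O=c1cc(-c2ccc(OCc3ccccc3)c(OCc3ccccc3)c2)oc2c(-c3c(CO)ccc(OCc4ccccc4)c3OCc3ccccc3)c(O)cc(OCc3ccccc3)c12 | intermediate
26 | 5,7-bis(benzyloxy)-2-[3,4-bis(benzyloxy)phenyl]-8-[2,3-bis(benzyloxy)-6-(hydroxymethyl)phenyl]-4H-chromen-4-one | O=c1cc(-c2ccc(OCc3ccccc3)c(OCc3ccccc3)c2)oc2c(-c3c(CO)ccc(OCc4ccccc4)c3OCc3ccccc3)c(OCc3ccccc3)cc(OCc3ccccc3)c12 | intermediate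
27 | 3,4-bis(benzyloxy)-2-{5,7-bis(benzyloxy)-2-[3,4-bis(benzyloxy)phenyl]-4-oxo-4H-chromen-8-yl}benzaldehyde | O=Cc1ccc(OCc2ccccc2)c(OCc2ccccc2)c1-c1c(OCc2ccccc2)cc(OCc2ccccc2)c2c(=O)cc(-c3ccc(OCc4ccccc4)c(OCc4ccccc4)c3)oc12 | intermediate
28 | 2,4,6-trihydroxyacetophenone | CC(=O)c1c(O)cc(O)cc1O | starting material
29 | 1-[2,4-bis(benzyloxy)-6-hydroxyphenyl]ethan-1-one | CC(=O)c1c(O)cc(OCc2ccccc2)cc1OCc1ccccc1 | intermediate
30 | tert-butyl 3-[2,4-bis(benzyloxy)-6-hydroxyphenyl]-3-oxopropanoate | CC(C)(C)OC(=O)CC(=O)c1c(O)cc(OCc2ccccc2)cc1OCc1ccccc1 | intermediate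
31 | tert-butyl 2-[2,4-bis(benzyloxy)-6-hydroxybenzoyl]-3-[3,4-bis(benzyloxy)-2-Fl-phenyl]prop-2-enoate (alkene geometry unassigned) | CC(C)(C)OC(=O)C(=Cc1ccc(OCc2ccccc2)c(OCc2ccccc2)c1-c1c(OCc2ccccc2)cc(OCc2ccccc2)c2c(=O)cc(-c3ccc(OCc4ccccc4)c(OCc4ccccc4)c3)oc12)C(=O)c1c(O)cc(OCc2ccccc2)cc1OCc1ccccc1 | intermediate
32 | tert-butyl (2S)-5,7-bis(benzyloxy)-2-[3,4-bis(benzyloxy)-2-Fl-phenyl]-4-oxochromane-3-carboxylate (C3 epimers) | O=C1C(C(=O)OC(C)(C)C)[C@@H](c2ccc(OCc3ccccc3)c(OCc3ccccc3)c2-c2c(OCc3ccccc3)cc(OCc3ccccc3)c3c(=O)cc(-c4ccc(OCc5ccccc5)c(OCc5ccccc5)c4)oc23)Oc2cc(OCc3ccccc3)cc(OCc3ccccc3)c21 | intermediate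
33 | (2S)-5,7-bis(benzyloxy)-2-[3,4-bis(benzyloxy)-2-Fl-phenyl]-2,3-dihydro-4H-chromen-4-one (octabenzyl ether of the target) | O=C1C[C@@H](c2ccc(OCc3ccccc3)c(OCc3ccccc3)c2-c2c(OCc3ccccc3)cc(OCc3ccccc3)c3c(=O)cc(-c4ccc(OCc5ccccc5)c(OCc5ccccc5)c4)oc23)Oc2cc(OCc3ccccc3)cc(OCc3ccccc3)c21 | intermediate
34 | (2S)-2-{2-[2-(3,4-dihydroxyphenyl)-5,7-dihydroxy-4-oxo-4H-chromen-8-yl]-3,4-dihydroxyphenyl}-5,7-dihydroxy-2,3-dihydro-4H-chromen-4-one | O=C1C[C@@H](c2ccc(O)c(O)c2-c2c(O)cc(O)c3c(=O)cc(-c4ccc(O)c(O)c4)oc23)Oc2cc(O)cc(O)c21 | target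

Total step count: 19. Longest linear sequence: 15 steps (steps 1–6, 8, 9, 11–14, 17–19).

Steps most likely to fail

Step 8 (benzannulation).
- **What may go wrong:** The vinylogous-ester stabilisation of 13 may push its ring opening to temperatures at which 11 undergoes O-to-C silyl migration. The two ortho substituents of ring B' may also slow the [2+2] capture, so that the vinylketene is consumed by dimerisation or by acylating the product phenol.
- **Fallback (sets out from 11, returns at 18):** The same vinylketene is released without heat by 1,4-dehydrochlorination. Commercial ethyl (E)-3-ethoxybut-2-enoate is transetherified with benzyl alcohol (cat. TsOH, removal of ethanol) to ethyl (E)-3-(benzyloxy)but-2-enoate F1. This is saponified (LiOH, aqueous THF, then mild acid) to (E)-3-(benzyloxy)but-2-enoic acid F2, which oxalyl chloride with catalytic DMF converts into (E)-3-(benzyloxy)but-2-enoyl chloride F3. Slow addition of F3 to 11 and Et3N in CH2Cl2 at room temperature generates 14 in the presence of the ynol ether, and 15 is now isolated. Heating 15 alone in toluene leaves only the two unimolecular pericyclic events through 16 and 17 before 18.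

Step 11 (carbonylative annulation).
- **What may go wrong:** Oxidative addition into an electron-rich aryl iodide with two ortho oxygens may be slow. Protodeiodination, direct non-carbonylative alkynylation followed by benzofuran closure, or five-membered closure to the aurone could then compete. Incomplete regiocontrol in step 9 would add to the loss.
- **Fallback (sets out from 18, bypasses steps 9 and 11, returns at 24):** Magnesium-phenoxide-directed ortho-formylation (MgCl2, Et3N, paraformaldehyde, MeCN, reflux) can only reach C4a'' and gives 3-Ar1-6-(benzyloxy)-2-hydroxy-4-(TIPSO)benzaldehyde F4. Addition of the lithium acetylide of 21 (2.2 equiv, THF, −78 °C) gives 1-[3-Ar1-6-(benzyloxy)-2-hydroxy-4-(TIPSO)phenyl]-3-[3,4-bis(benzyloxy)phenyl]prop-2-yn-1-ol F5. MnO2 in CH2Cl2 oxidises F5 to ynone 22, now isolated, and warming 22 with Et2NH in ethanol closes ring C'' through 23 to 24.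

Step 18 (asymmetric oxa-Michael closure).
- **What may go wrong:** The very large ortho substituent on ring B' and the uncontrolled axis (matched and mismatched atropisomers) may erode facial selectivity. Uncatalysed cyclisation already during step 17 would deliver racemic material. Reversible ring opening during the warm decarboxylation may lower the enantiomeric purity.
- **Fallback (sets out from 27 and 29, returns at 33):** Claisen–Schmidt condensation (KOH, EtOH/THF, rt) gives (E)-1-[2,4-bis(benzyloxy)-6-hydroxyphenyl]-3-[3,4-bis(benzyloxy)-2-Fl-phenyl]prop-2-en-1-one F6. NaOAc in refluxing ethanol cyclises it to racemic 5,7-bis(benzyloxy)-2-[3,4-bis(benzyloxy)-2-Fl-phenyl]-2,3-dihydro-4H-chromen-4-one F7. Kinetic resolution by asymmetric transfer hydrogenation (RuCl(p-cymene)[(R,R)-TsDPEN], HCO2H/Et3N, rt, stopped near half conversion) reduces the 2R enantiomer to (2R,4R)-5,7-bis(benzyloxy)-2-[3,4-bis(benzyloxy)-2-Fl-phenyl]chroman-4-ol F8. The unreacted ketone is recovered as 33.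

Further compounds
F1 | step 8 | ethyl (E)-3-(benzyloxy)but-2-enoate | CCOC(=O)/C=C(\C)OCc1ccccc1
F2 | step 8 | (E)-3-(benzyloxy)but-2-enoic acid | OC(=O)/C=C(\C)OCc1ccccc1
F3 | step 8 | (E)-3-(benzyloxy)but-2-enoyl chloride | ClC(=O)/C=C(\C)OCc1ccccc1
F4 | step 11 | 3-Ar1-6-(benzyloxy)-2-hydroxy-4-(TIPSO)benzaldehyde | O=Cc1c(OCc2ccccc2)cc(O[Si](C(C)C)(C(C)C)C(C)C)c(-c2c(CO[Si](C)(C)C(C)(C)C)ccc(OCc3ccccc3)c2OCc2ccccc2)c1O
F5 | step 11 | 1-[3-Ar1-6-(benzyloxy)-2-hydroxy-4-(TIPSO)phenyl]-3-[3,4-bis(benzyloxy)phenyl]prop-2-yn-1-ol (racemic carbinol) | OC(C#Cc1ccc(OCc2ccccc2)c(OCc2ccccc2)c1)c1c(OCc2ccccc2)cc(O[Si](C(C)C)(C(C)C)C(C)C)c(-c2c(CO[Si](C)(C)C(C)(C)C)ccc(OCc3ccccc3)c2OCc2ccccc2)c1O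
F6 | step 18 | (E)-1-[2,4-bis(benzyloxy)-6-hydroxyphenyl]-3-[3,4-bis(benzyloxy)-2-Fl-phenyl]prop-2-en-1-one | O=C(/C=C/c1ccc(OCc2ccccc2)c(OCc2ccccc2)c1-c1c(OCc2ccccc2)cc(OCc2ccccc2)c2c(=O)cc(-c3ccc(OCc4ccccc4)c(OCc4ccccc4)c3)oc12)c1c(O)cc(OCc2ccccc2)cc1OCc1ccccc1
F7 | step 18 | racemic 5,7-bis(benzyloxy)-2-[3,4-bis(benzyloxy)-2-Fl-phenyl]-2,3-dihydro-4H-chromen-4-one | O=C1CC(c2ccc(OCc3ccccc3)c(OCc3ccccc3)c2-c2c(OCc3ccccc3)cc(OCc3ccccc3)c3c(=O)cc(-c4ccc(OCc5ccccc5)c(OCc5ccccc5)c4)oc23)Oc2cc(OCc3ccccc3)cc(OCc3ccccc3)c21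
F8 | step 18 | (2R,4R)-5,7-bis(benzyloxy)-2-[3,4-bis(benzyloxy)-2-Fl-phenyl]chroman-4-ol | O[C@@H]1C[C@H](c2ccc(OCc3ccccc3)c(OCc3ccccc3)c2-c2c(OCc3ccccc3)cc(OCc3ccccc3)c3c(=O)cc(-c4ccc(OCc5ccccc5)c(OCc5ccccc5)c4)oc23)Oc2cc(OCc3ccccc3)cc(OCc3ccccc3)c21
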